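The 36-membered lactone ring is opened at the O35–C1 ester bond and the chain is cut on both sides of C27, the central carbinol of the only 1,3,5-triol (C25/C27/C29), which sits between the methylenes C26 and C28. In one flask a 2-silyl-1,3-dithiane serves as the C27 acyl anion and joins two terminal epoxides, forming C26–C27 and C27–C28 while leaving O25 silylated, O29 free and C27 at the ketone level for a hydroxyl-directed anti reduction. The precursors are a C4–C26 epoxide (five silyl ethers, C4=C5 alkene) and a C28–C40 epoxide (C33 silyl ether, C35 PMB ether), each enantiopure at its oxirane carbon.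

Key step: step 32

Remark on naming: carbon numbers are those of the target (C1 lactone carbonyl, C35 ring O–CH, C36 methyl-bearing carbon, C40 chain end). For chain intermediates "target configuration" means the spatial arrangement the centre has in the target (7S, 9R, 13S, 17R, 21R, 25S, 27S, 29S, 33R, 35R, 36S there). CIP letters shift with the protecting groups, so the SMILES in the compound list defines each compound. TBS = tert-butyldimethylsilyl, PMB = 4-methoxybenzyl, salen = N,N′-bis(3,5-di-tert-butylsalicylidene)cyclohexane-1,2-diamine dianion.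

Assumption: (R)-BINAP in the iridium allylation is taken to give the (R)-carbinol whenever the carbinol substituent outranks allyl, and (S,S)-(salen)Co(OAc) to leave (S)-alkyloxiranes unreacted. If either sense proves opposite, the mirror-image ligand is used.

**Linchpin**

Step 1
Reactants: 1 1,3-dithiane
Product: 3 2-(tert-butyldimethylsilyl)-1,3-dithiane, via 2-lithio-1,3-dithiane 2 (not isolated)
Conditions: n-BuLi, THF, −30 °C; TBSCl, −78 °C → rt
Reagents that add atoms: tert-butyldimethylsilyl chloride, C[Si](C)(Cl)C(C)(C)C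
Why: C2 lithiation of the dithiane (Corey–Seebach umpolung) followed by C-silylation with the chlorosilane is the routine way to 2-silyl dithianes.

**West epoxide, C4–C26 (steps 2–20)**

Step 2
Reactants: 4 pentane-1,5-diol
Product: 5 5-[(4-methoxybenzyl)oxy]pentan-1-ol (C21–C25 unit)
Conditions: NaH (1 equiv), PMBCl (1 equiv), Bu4NI (cat.), THF/DMF, 0 °C → rt, diol in threefold excess
Reagents that add atoms: 4-methoxybenzyl chloride, COc1ccc(CCl)cc1
Why: Williamson etherification of a symmetrical diol used in excess should stop largely at the mono-ether, and the surplus diol is washed out with water.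

Step 3
Reactants: 5 5-[(4-methoxybenzyl)oxy]pentan-1-ol; 6 allyl acetate
Product: 7 (S)-8-[(4-methoxybenzyl)oxy]oct-1-en-4-ol (C18–C25; new carbinol C21)
Conditions: [Ir(cod)Cl]2 (2.5 mol %), (R)-BINAP (5 mol %), 4-chloro-3-nitrobenzoic acid (10 mol %), Cs2CO3 (20 mol %), THF, 100 °C
Reagents that add atoms: none
Why: Krische allylation from the alcohol oxidation level, in which the iridium catalyst dehydrogenates C21, transfers allyl to the transient aldehyde and returns the hydrogen, so that (R)-BINAP should set C21 in the target sense by catalyst control.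

Step 4
Reactants: 7 (S)-8-[(4-methoxybenzyl)oxy]oct-1-en-4-ol
Product: 8 (S)-4-(TBS-oxy)-8-(PMB-oxy)oct-1-ene
Conditions: TBSCl, imidazole, DMF, rt
Reagents that add atoms: tert-butyldimethylsilyl chloride, C[Si](C)(Cl)C(C)(C)C
Why: Imidazole-assisted silylation of a secondary alcohol is standard and leaves the PMB ether and the alkene untouched.

Step 5
Reactants: 8 (S)-4-(TBS-oxy)-8-(PMB-oxy)oct-1-ene
Product: 9 (S)-5-(TBS-oxy)-9-(PMB-oxy)nonanal (CHO = C17)
Conditions: Rh(acac)(CO)2 (1 mol %), Xantphos (2 mol %), CO/H2 (1:1, 10 bar), toluene, 70 °C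
Reagents that add atoms: carbon monoxide, [C-]#[O+]
Why: Rhodium-catalysed hydroformylation with a wide-bite-angle diphosphine should place the formyl group on the terminal alkene carbon and so supply the one carbon needed for the 1,5-diol spacing.

Step 6
Reactants: 9 (S)-5-(TBS-oxy)-9-(PMB-oxy)nonanal; 6 allyl acetate
Product: 10 C14–C25 homoallylic alcohol (HO–C17; TBSO–C21; PMBO–C25; alkene C14=C15; C17 and C21 target configuration)
Conditions: [Ir(cod)Cl]2 (2.5 mol %), (R)-BINAP (5 mol %), 4-chloro-3-nitrobenzoic acid (10 mol %), Cs2CO3 (20 mol %), i-PrOH (2 equiv), THF, 100 °C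
Reagents that add atoms: none
Why: Krische allylation at the aldehyde level with isopropanol as hydrogen donor, where the (R)-BINAP catalyst should set C17 by catalyst control because the remote C21 centre exerts no bias.

Step 7
Reactants: 10 C14–C25 homoallylic alcohol
Product: 11 C14–C25 bis-silyl ether (TBSO at C17 and C21)
Conditions: TBSCl, imidazole, DMF, rt
Reagents that add atoms: tert-butyldimethylsilyl chloride, C[Si](C)(Cl)C(C)(C)C
Why: Standard imidazole-assisted silylation of the new secondary alcohol.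

Step 8
Reactants: 11 C14–C25 bis-silyl ether
Product: 12 C13–C25 aldehyde (CHO = C13)
Conditions: Rh(acac)(CO)2 (1 mol %), Xantphos (2 mol %), CO/H2 (1:1, 10 bar), toluene, 70 °C
Reagents that add atoms: carbon monoxide, [C-]#[O+]
Why: Linear-selective hydroformylation of the only alkene, as in step 5.

Step 9
Reactants: 12 C13–C25 aldehyde; 6 allyl acetate
Product: 13 C10–C25 homoallylic alcohol (HO–C13; alkene C10=C11; C13, C17 and C21 target configuration)
Conditions: [Ir(cod)Cl]2 (2.5 mol %), (R)-BINAP (5 mol %), 4-chloro-3-nitrobenzoic acid (10 mol %), Cs2CO3 (20 mol %), i-PrOH (2 equiv), THF, 100 °C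
Reagents that add atoms: none
Why: Krische allylation at the aldehyde level, in which (R)-BINAP should set C13 by catalyst control.

Step 10
Reactants: 13 C10–C25 homoallylic alcohol
Product: 14 C10–C25 tris-silyl ether (TBSO at C13, C17 and C21)
Conditions: TBSCl, imidazole, DMF, rt
Reagents that add atoms: tert-butyldimethylsilyl chloride, C[Si](C)(Cl)C(C)(C)C
Why: Standard imidazole-assisted silylation.

Step 11
Reactants: 14 C10–C25 tris-silyl ether
Product: 15 C9–C25 aldehyde (CHO = C9)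
Conditions: Rh(acac)(CO)2 (1 mol %), Xantphos (2 mol %), CO/H2 (1:1, 10 bar), toluene, 70 °C
Reagents that add atoms: carbon monoxide, [C-]#[O+]
Why: Linear-selective hydroformylation, as in step 5.

Step 12
Reactants: 15 C9–C25 aldehyde; 6 allyl acetate
Product: 16 C6–C25 homoallylic alcohol (HO–C9; alkene C6=C7; C9, C13, C17 and C21 target configuration)
Conditions: [Ir(cod)Cl]2 (2.5 mol %), (S)-BINAP (5 mol %), 4-chloro-3-nitrobenzoic acid (10 mol %), Cs2CO3 (20 mol %), i-PrOH (2 equiv), THF, 100 °C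
Reagents that add atoms: none
Why: Krische allylation at the aldehyde level, where the switch to (S)-BINAP should deliver the opposite facial sense required at C9 by catalyst control.

Step 13
Reactants: 16 C6–C25 homoallylic alcohol
Product: 17 C6–C25 tetrakis-silyl ether (TBSO at C9, C13, C17 and C21)
Conditions: TBSCl, imidazole, DMF, rt
Reagents that add atoms: tert-butyldimethylsilyl chloride, C[Si](C)(Cl)C(C)(C)C
Why: Standard imidazole-assisted silylation.

Step 14
Reactants: 17 C6–C25 tetrakis-silyl ether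
Product: 19 C7–C25 primary alcohol (HO–C7H2), via C7 aldehyde 18 (not isolated)
Conditions: OsO4 (2 mol %), NaIO4 (4 equiv), 2,6-lutidine, dioxane/H2O, rt; extractive work-up; NaBH4, MeOH, 0 °C
Reagents that add atoms: osmium tetroxide, O=[Os](=O)(=O)=O (oxygen carrier, replenished by sodium periodate, [Na+].[O-]I(=O)(=O)=O)
Why: Lemieux–Johnson cleavage is used instead of ozone because it spares the electron-rich PMB ring, and immediate borohydride reduction avoids storing the elimination-prone β-silyloxy aldehyde.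

Step 15
Reactants: 19 C7–C25 primary alcohol; 6 allyl acetate
Product: 20 C4–C25 homoallylic alcohol (HO–C7; alkene C4=C5; C7, C9, C13, C17 and C21 target configuration)
Conditions: [Ir(cod)Cl]2 (2.5 mol %), (S)-BINAP (5 mol %), 4-chloro-3-nitrobenzoic acid (10 mol %), Cs2CO3 (20 mol %), THF, 100 °C
Reagents that add atoms: none
Why: Krische allylation from the alcohol level generates the β-silyloxy aldehyde only transiently, and the (S)-BINAP catalyst should override 1,3-induction to set C7 syn to C9.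

Step 16
Reactants: 20 C4–C25 homoallylic alcohol
Product: 21 C4–C25 pentakis-silyl ether (TBSO at C7, C9, C13, C17 and C21; PMBO–C25)
Conditions: TBSCl, imidazole, DMF, rt
Reagents that add atoms: tert-butyldimethylsilyl chloride, C[Si](C)(Cl)C(C)(C)C
Why: Standard imidazole-assisted silylation.

Step 17
Reactants: 21 C4–C25 pentakis-silyl ether
Product: 22 C4–C25 primary alcohol (HO–C25H2)
Conditions: DDQ, CH2Cl2/pH 7 buffer, 0 °C
Reagents that add atoms: none
Why: Oxidative PMB cleavage by DDQ (benzylic oxocarbenium ion, then hydrolysis) is selective for the electron-rich benzyl ether over silyl ethers and the terminal alkene.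

Step 18
Reactants: 22 C4–C25 primary alcohol
Product: 23 C4–C25 aldehyde (CHO = C25)
Conditions: Dess–Martin periodinane, NaHCO3, CH2Cl2, 0 °C → rt
Reagents that add atoms: none
Why: Buffered Dess–Martin oxidation stops at the aldehyde and tolerates silyl ethers and the alkene.

Step 19
Reactants: 23 C4–C25 aldehyde
Product: 24 C4–C26 oxirane as a mixture of C25 epimers
Conditions: Me3S+ I−, n-BuLi, THF, −10 °C; then 23, −10 °C → rt
Reagents that add atoms: trimethylsulfonium iodide, C[S+](C)C.[I-]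
Why: Corey–Chaykovsky methylene transfer builds the oxirane from the aldehyde, a choice forced by the C4=C5 alkene, which no alkene epoxidation at C25=C26 could spare; C25 forms without control and is corrected in step 20.

Step 20
Reactants: 24 C4–C26 oxirane (C25 epimers)
Product: 25 west epoxide, (25S)-oxirane C25–C26 with TBSO at C7, C9, C13, C17 and C21 and alkene C4=C5
Conditions: (S,S)-(salen)Co(OAc) (2 mol %), H2O (0.55 equiv), THF, 0 °C → rt
Reagents that add atoms: none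
Why: Jacobsen hydrolytic kinetic resolution, in which the (S,S)-catalyst should hydrate only the (25R)-oxirane so that the (25S)-epimer remains and is separated from the polar diol; C25 is set by catalyst control.

**East epoxide, C28–C40 (steps 21–31)**

Step 21
Reactants: 26 (S)-4-benzyloxazolidin-2-one; 27 hexanoyl chloride
Product: 28 (S)-4-benzyl-3-hexanoyloxazolidin-2-one
Conditions: Et3N, DMAP (cat.), CH2Cl2, 0 °C → rt
Reagents that add atoms: none
Why: N-Acylation of the oxazolidinone by the acid chloride under nucleophilic catalysis is a standard entry to Evans imides.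

Step 22
Reactants: 28 (S)-4-benzyl-3-hexanoyloxazolidin-2-one
Product: 30 (S)-4-benzyl-3-[(S)-2-methylhexanoyl]oxazolidin-2-one, via sodium Z-enolate 29 (not isolated)
Conditions: NaN(SiMe3)2, THF, −78 °C; MeI, −78 °C
Reagents that add atoms: iodomethane, CI
Why: Evans asymmetric alkylation, in which the chelated Z-enolate is methylated on the face remote from the benzyl group and should set C36 as (S), the minor diastereomer being removed by chromatography.

Step 23
Reactants: 30 (S)-4-benzyl-3-[(S)-2-methylhexanoyl]oxazolidin-2-one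
Product: 31 (S)-2-methylhexan-1-ol (C35–C40)
Conditions: LiBH4, MeOH (1 equiv), Et2O, 0 °C
Reagents that add atoms: none
Why: Reductive cleavage of the imide by LiBH4 attacks the exocyclic carbonyl and releases the alcohol without epimerising C36.

Step 24
Reactants: 31 (S)-2-methylhexan-1-ol; 6 allyl acetate
Product: 32 (4R,5S)-5-methylnon-1-en-4-ol (C32–C40; new carbinol C35)
Conditions: [Ir(cod)Cl]2 (2.5 mol %), (R)-BINAP (5 mol %), 4-chloro-3-nitrobenzoic acid (10 mol %), Cs2CO3 (20 mol %), THF, 100 °C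
Reagents that add atoms: none
Why: Krische allylation from the alcohol level never accumulates the epimerisable α-branched aldehyde, and the (R)-BINAP catalyst should set C35 as (R), anti to the C36 methyl, against the weak Felkin preference.

Step 25
Reactants: 32 (4R,5S)-5-methylnon-1-en-4-ol
Product: 33 1-methoxy-4-({[(4R,5S)-5-methylnon-1-en-4-yl]oxy}methyl)benzene (C35 PMB ether)
Conditions: NaH, PMBCl, Bu4NI (cat.), DMF, 0 °C → rt
Reagents that add atoms: 4-methoxybenzyl chloride, COc1ccc(CCl)cc1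
Why: Williamson etherification installs the one protecting group that can later be removed oxidatively in the presence of nine silyl ethers.

Step 26
Reactants: 33 C35 PMB ether
Product: 35 (3R,4S)-3-[(4-methoxybenzyl)oxy]-4-methyloctan-1-ol (HO–C33H2), via C33 aldehyde 34 (not isolated)
Conditions: OsO4 (2 mol %), NaIO4 (4 equiv), 2,6-lutidine, dioxane/H2O, rt; extractive work-up; NaBH4, MeOH, 0 °C
Reagents that add atoms: osmium tetroxide, O=[Os](=O)(=O)=O (oxygen carrier, replenished by sodium periodate, [Na+].[O-]I(=O)(=O)=O)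
Why: Lemieux–Johnson cleavage spares the PMB ring, and reduction gives the β-alkoxy alcohol needed for alcohol-level allylation.

Step 27
Reactants: 35 (3R,4S)-3-[(4-methoxybenzyl)oxy]-4-methyloctan-1-ol; 6 allyl acetate
Product: 36 (4R,6R,7S)-6-[(4-methoxybenzyl)oxy]-7-methylundec-1-en-4-ol (C30–C40; new carbinol C33)
Conditions: [Ir(cod)Cl]2 (2.5 mol %), (R)-BINAP (5 mol %), 4-chloro-3-nitrobenzoic acid (10 mol %), Cs2CO3 (20 mol %), THF, 100 °C
Reagents that add atoms: none
Why: Krische allylation from the alcohol level, where the (R)-BINAP catalyst should set C33 as (R), 1,3-syn to O35, by catalyst control over the weak induction of the β-alkoxy aldehyde.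

Step 28
Reactants: 36 C30–C40 homoallylic alcohol
Product: 37 C33 TBS ether of 36
Conditions: TBSCl, imidazole, DMF, rt
Reagents that add atoms: tert-butyldimethylsilyl chloride, C[Si](C)(Cl)C(C)(C)C
Why: Standard imidazole-assisted silylation.

Step 29
Reactants: 37 C33 TBS ether
Product: 38 (5R,7R,8S)-5-(TBS-oxy)-7-(PMB-oxy)-8-methyldodecanal (CHO = C29)
Conditions: Rh(acac)(CO)2 (1 mol %), Xantphos (2 mol %), CO/H2 (1:1, 10 bar), toluene, 70 °C
Reagents that add atoms: carbon monoxide, [C-]#[O+]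
Why: Linear-selective hydroformylation of the only alkene adds C29 at the aldehyde level.

Step 30
Reactants: 38 C29 aldehyde
Product: 39 C28–C40 oxirane as a mixture of C29 epimers
Conditions: Me3S+ I−, n-BuLi, THF, −10 °C; then 38, −10 °C → rt
Reagents that add atoms: trimethylsulfonium iodide, C[S+](C)C.[I-]
Why: Corey–Chaykovsky methylene transfer converts the aldehyde directly into the terminal oxirane; C29 forms without control and is corrected in step 31.

Step 31
Reactants: 39 C28–C40 oxirane (C29 epimers)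
Product: 40 east epoxide, (29S,33R,35R,36S)-oxirane C28–C29 with C33 TBS ether and C35 PMB ether
Conditions: (S,S)-(salen)Co(OAc) (2 mol %), H2O (0.55 equiv), THF, 0 °C → rt
Reagents that add atoms: none
Why: Jacobsen hydrolytic kinetic resolution, in which the (S,S)-catalyst should hydrate the (29R)-oxirane and leave the (29S)-epimer; C29 is set by catalyst control.

**Fragment union and endgame**

Step 32
Reactants: 3 2-(tert-butyldimethylsilyl)-1,3-dithiane; 25 west epoxide; 40 east epoxide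
Product: 44 C4–C40 chain with C27 as 1,3-dithiane, O25 as TBS ether and free C29 hydroxyl, via lithiated silyl dithiane 41 (not isolated), via C25 lithium alkoxide 42 (not isolated), via Brook-rearranged C27 anion 43 (not isolated)
Conditions: 3 (1.05 equiv), t-BuLi (1.05 equiv), Et2O, −78 → −45 °C; 25 (1.0 equiv), Et2O, −78 → −25 °C; then 40 (1.1 equiv) in Et2O with HMPA, −78 → 0 °C; aq. NH4Cl
Reagents that add atoms: none
Why: tert-Butyllithium removes H2 of 3 and the hindered carbanion 41 opens 25 by SN2 attack at the unsubstituted oxirane carbon C26, giving alkoxide 42, which is stable in ether because silicon does not migrate without a polar additive. HMPA then triggers the 1,4-Brook rearrangement (silyl shift from C27 to O25 through a pentacoordinate silicate), which silylates O25 and unveils dithiane anion 43; this opens 40 at C28, and the C29 alkoxide is protonated on work-up. The closest known reaction type is the solvent-gated three-component anion relay coupling of a 2-silyl-1,3-dithiane with two different epoxides. No ring is closed and no stereocentre is created: C25 and C29 are carried in from 25 and 40 and stay untouched because both substitutions occur at CH2 termini. The step needs terminal regioselectivity, secured by the monosubstituted oxiranes, and strict ordering of the two alkylations, secured by running the first in ether with one equivalent of 25 and adding HMPA only together with 40. The silyl ethers, the PMB ether and the C4=C5 alkene are inert to the dithiane anions.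

Step 33
Reactants: 44 C4–C40 dithiane
Product: 45 C27 ketone (C29 hydroxyl free; O25 silylated)
Conditions: MeI, CaCO3, MeCN/H2O (9:1), 45 °C
Reagents that add atoms: water, O
Why: Alkylative dithiane hydrolysis (S-methylation, ring opening, hydrolysis of the thionium ion) under carbonate buffering avoids mercury salts and oxidants, which would endanger the alkene and the PMB ether.

Step 34
Reactants: 45 C27 ketone
Product: 46 C27,C29 anti-diol (C27 target configuration)
Conditions: Me4NBH(OAc)3, MeCN/AcOH (1:1), −30 °C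
Reagents that add atoms: none
Why: Evans–Saksena reduction, in which the C29 hydroxyl binds boron and delivers hydride intramolecularly through a chair transition state, should set C27 anti to C29 and hence syn to C25, while the silylated O25 cannot direct.

Step 35
Reactants: 46 C27,C29 anti-diol
Product: 47 C4–C40 nona-silyl ether (TBSO at C7, C9, C13, C17, C21, C25, C27, C29 and C33; PMBO–C35; alkene C4=C5)
Conditions: TBSOTf, 2,6-lutidine, CH2Cl2, −78 → 0 °C
Reagents that add atoms: tert-butyldimethylsilyl triflate, C[Si](C)(OS(=O)(=O)C(F)(F)F)C(C)(C)C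
Why: The silyl triflate silylates both hindered secondary hydroxyls, and the PMB ether tolerates it at low temperature.

Step 36
Reactants: 48 methyl but-2-ynoate
Product: 49 methyl (Z)-3-iodobut-2-enoate
Conditions: NaI, AcOH, 115 °C
Reagents that add atoms: sodium iodide, [Na+].[I-]
Why: Conjugate hydroiodination of the ynoate (iodide addition, then protonation anti to iodine) should give the Z-iodoenoate with iodine cis to the ester.

Step 37
Reactants: 47 C4–C40 nona-silyl ether; 49 methyl (Z)-3-iodobut-2-enoate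
Product: 51 C1–C40 methyl (Z)-enoate (PMBO–C35), via C4 alkylborane 50 (not isolated)
Conditions: 9-BBN, THF, rt; then 49, Pd(dppf)Cl2 (10 mol %), AsPh3, Cs2CO3, DMF/H2O, rt
Reagents that add atoms: none
Why: Anti-Markovnikov hydroboration of the only alkene followed by B-alkyl Suzuki–Miyaura coupling, which retains the vinyl iodide geometry, should join C4 to C3 and give the Z-trisubstituted enoate.

Step 38
Reactants: 51 C1–C40 methyl (Z)-enoate
Product: 52 C35 alcohol methyl ester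
Conditions: DDQ, CH2Cl2/pH 7 buffer, 0 °C
Reagents that add atoms: none
Why: Oxidative PMB cleavage by DDQ frees only O35, since silyl ethers and the electron-poor enoate are inert.

Step 39
Reactants: 52 C35 alcohol methyl ester
Product: 53 seco acid (C1 carboxylic acid; C35 hydroxyl)
Conditions: LiOH·H2O, THF/MeOH/H2O, rt → 40 °C; then 0.5 M HCl to pH 4, 0 °C
Reagents that add atoms: lithium hydroxide, [Li+].[OH-]
Why: Saponification by acyl substitution leaves the C2=C3 geometry and the secondary silyl ethers untouched.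

Step 40
Reactants: 53 seco acid
Product: 55 nona-TBS 36-membered macrolactone, via mixed anhydride 54 (not isolated)
Conditions: 2-methyl-6-nitrobenzoic anhydride, DMAP, toluene, rt, slow addition of 53 (final 1 mM)
Reagents that add atoms: none
Why: Shiina macrolactonization (mixed anhydride, then DMAP-mediated acyl transfer to O35 at high dilution) closes the ring under mild conditions chosen to keep the C2=C3 geometry.

Step 41
Reactants: 55 nona-TBS macrolactone
Product: 56 CNP0126363.4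
Conditions: HF·pyridine, pyridine, THF, 0 °C → rt
Reagents that add atoms: none
Why: Buffered fluoride cleavage of all nine silyl ethers should leave the lactone and the Z-enoate intact and give the target.

**Compound list**

1 | 1,3-dithiane | C1CSCSC1 | starting material
2 | 2-lithio-1,3-dithiane | [Li]C1SCCCS1 | intermediate (not isolated)
3 | 2-(tert-butyldimethylsilyl)-1,3-dithiane | CC(C)(C)[Si](C)(C)C1SCCCS1 | intermediate
4 | pentane-1,5-diol | OCCCCCO | starting material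
5 | 5-[(4-methoxybenzyl)oxy]pentan-1-ol | COc1ccc(COCCCCCO)cc1 | intermediate
6 | allyl acetate | C=CCOC(C)=O | starting material
7 | (S)-8-[(4-methoxybenzyl)oxy]oct-1-en-4-ol | COc1ccc(COCCCC[C@H](O)CC=C)cc1 | intermediate
8 | (S)-4-(TBS-oxy)-8-(PMB-oxy)oct-1-ene | COc1ccc(COCCCC[C@H](O[Si](C)(C)C(C)(C)C)CC=C)cc1 | intermediate
9 | (S)-5-(TBS-oxy)-9-(PMB-oxy)nonanal | COc1ccc(COCCCC[C@H](O[Si](C)(C)C(C)(C)C)CCCC=O)cc1 | intermediate
10 | C14–C25 homoallylic alcohol (HO–C17, TBSO–C21, PMBO–C25, C14=C15) | COc1ccc(COCCCC[C@H](O[Si](C)(C)C(C)(C)C)CCC[C@H](O)CC=C)cc1 | intermediate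
11 | C14–C25 bis-silyl ether | COc1ccc(COCCCC[C@H](O[Si](C)(C)C(C)(C)C)CCC[C@H](O[Si](C)(C)C(C)(C)C)CC=C)cc1 | intermediate
12 | C13–C25 aldehyde | COc1ccc(COCCCC[C@H](O[Si](C)(C)C(C)(C)C)CCC[C@H](O[Si](C)(C)C(C)(C)C)CCCC=O)cc1 | intermediate
13 | C10–C25 homoallylic alcohol (HO–C13, C10=C11) | COc1ccc(COCCCC[C@H](O[Si](C)(C)C(C)(C)C)CCC[C@H](O[Si](C)(C)C(C)(C)C)CCC[C@H](O)CC=C)cc1 | intermediate
14 | C10–C25 tris-silyl ether | COc1ccc(COCCCC[C@H](O[Si](C)(C)C(C)(C)C)CCC[C@H](O[Si](C)(C)C(C)(C)C)CCC[C@H](O[Si](C)(C)C(C)(C)C)CC=C)cc1 | intermediate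
15 | C9–C25 aldehyde | COc1ccc(COCCCC[C@H](O[Si](C)(C)C(C)(C)C)CCC[C@H](O[Si](C)(C)C(C)(C)C)CCC[C@H](O[Si](C)(C)C(C)(C)C)CCCC=O)cc1 | intermediate
16 | C6–C25 homoallylic alcohol (HO–C9, C6=C7) | COc1ccc(COCCCC[C@H](O[Si](C)(C)C(C)(C)C)CCC[C@H](O[Si](C)(C)C(C)(C)C)CCC[C@H](O[Si](C)(C)C(C)(C)C)CCC[C@@H](O)CC=C)cc1 | intermediate
17 | C6–C25 tetrakis-silyl ether | COc1ccc(COCCCC[C@H](O[Si](C)(C)C(C)(C)C)CCC[C@H](O[Si](C)(C)C(C)(C)C)CCC[C@H](O[Si](C)(C)C(C)(C)C)CCC[C@@H](O[Si](C)(C)C(C)(C)C)CC=C)cc1 | intermediate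
18 | C7–C25 aldehyde (CHO = C7) | COc1ccc(COCCCC[C@H](O[Si](C)(C)C(C)(C)C)CCC[C@H](O[Si](C)(C)C(C)(C)C)CCC[C@H](O[Si](C)(C)C(C)(C)C)CCC[C@@H](O[Si](C)(C)C(C)(C)C)CC=O)cc1 | intermediate (not isolated)
19 | C7–C25 primary alcohol (HO–C7H2) | COc1ccc(COCCCC[C@H](O[Si](C)(C)C(C)(C)C)CCC[C@H](O[Si](C)(C)C(C)(C)C)CCC[C@H](O[Si](C)(C)C(C)(C)C)CCC[C@@H](O[Si](C)(C)C(C)(C)C)CCO)cc1 | intermediate
20 | C4–C25 homoallylic alcohol (HO–C7, C4=C5) | COc1ccc(COCCCC[C@H](O[Si](C)(C)C(C)(C)C)CCC[C@H](O[Si](C)(C)C(C)(C)C)CCC[C@H](O[Si](C)(C)C(C)(C)C)CCC[C@@H](O[Si](C)(C)C(C)(C)C)C[C@@H](O)CC=C)cc1 | intermediate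
21 | C4–C25 pentakis-silyl ether (PMBO–C25) | COc1ccc(COCCCC[C@H](O[Si](C)(C)C(C)(C)C)CCC[C@H](O[Si](C)(C)C(C)(C)C)CCC[C@H](O[Si](C)(C)C(C)(C)C)CCC[C@@H](O[Si](C)(C)C(C)(C)C)C[C@@H](O[Si](C)(C)C(C)(C)C)CC=C)cc1 | intermediate
22 | C4–C25 primary alcohol (HO–C25H2) | OCCCC[C@H](O[Si](C)(C)C(C)(C)C)CCC[C@H](O[Si](C)(C)C(C)(C)C)CCC[C@H](O[Si](C)(C)C(C)(C)C)CCC[C@@H](O[Si](C)(C)C(C)(C)C)C[C@@H](O[Si](C)(C)C(C)(C)C)CC=C | intermediate
23 | C4–C25 aldehyde (CHO = C25) | O=CCCC[C@H](O[Si](C)(C)C(C)(C)C)CCC[C@H](O[Si](C)(C)C(C)(C)C)CCC[C@H](O[Si](C)(C)C(C)(C)C)CCC[C@@H](O[Si](C)(C)C(C)(C)C)C[C@@H](O[Si](C)(C)C(C)(C)C)CC=C | intermediate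
24 | C4–C26 oxirane, mixture of C25 epimers | C1OC1CCC[C@H](O[Si](C)(C)C(C)(C)C)CCC[C@H](O[Si](C)(C)C(C)(C)C)CCC[C@H](O[Si](C)(C)C(C)(C)C)CCC[C@@H](O[Si](C)(C)C(C)(C)C)C[C@@H](O[Si](C)(C)C(C)(C)C)CC=C | intermediate
25 | west epoxide, (25S)-oxirane C25–C26, TBSO at C7, C9, C13, C17, C21, alkene C4=C5 | C1O[C@H]1CCC[C@H](O[Si](C)(C)C(C)(C)C)CCC[C@H](O[Si](C)(C)C(C)(C)C)CCC[C@H](O[Si](C)(C)C(C)(C)C)CCC[C@@H](O[Si](C)(C)C(C)(C)C)C[C@@H](O[Si](C)(C)C(C)(C)C)CC=C | intermediate
26 | (S)-4-benzyloxazolidin-2-one | O=C1N[C@@H](Cc2ccccc2)CO1 | starting material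
27 | hexanoyl chloride | CCCCCC(Cl)=O | starting material
28 | (S)-4-benzyl-3-hexanoyloxazolidin-2-one | CCCCCC(=O)N1[C@@H](Cc2ccccc2)COC1=O | intermediate
29 | sodium (Z)-enolate of 28 | CCCC/C=C(\O[Na])N1[C@@H](Cc2ccccc2)COC1=O | intermediate (not isolated)
30 | (S)-4-benzyl-3-[(S)-2-methylhexanoyl]oxazolidin-2-one | CCCC[C@H](C)C(=O)N1[C@@H](Cc2ccccc2)COC1=O | intermediate
31 | (S)-2-methylhexan-1-ol | CCCC[C@H](C)CO | intermediate
32 | (4R,5S)-5-methylnon-1-en-4-ol | CCCC[C@H](C)[C@H](O)CC=C | intermediate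
33 | 1-methoxy-4-({[(4R,5S)-5-methylnon-1-en-4-yl]oxy}methyl)benzene | CCCC[C@H](C)[C@H](OCc1ccc(OC)cc1)CC=C | intermediate
34 | (3R,4S)-3-[(4-methoxybenzyl)oxy]-4-methyloctanal | CCCC[C@H](C)[C@H](OCc1ccc(OC)cc1)CC=O | intermediate (not isolated)
35 | (3R,4S)-3-[(4-methoxybenzyl)oxy]-4-methyloctan-1-ol | CCCC[C@H](C)[C@H](OCc1ccc(OC)cc1)CCO | intermediate
36 | (4R,6R,7S)-6-[(4-methoxybenzyl)oxy]-7-methylundec-1-en-4-ol | CCCC[C@H](C)[C@H](OCc1ccc(OC)cc1)C[C@H](O)CC=C | intermediate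
37 | C33 TBS ether of 36 | CCCC[C@H](C)[C@H](OCc1ccc(OC)cc1)C[C@H](O[Si](C)(C)C(C)(C)C)CC=C | intermediate
38 | (5R,7R,8S)-5-(TBS-oxy)-7-(PMB-oxy)-8-methyldodecanal | CCCC[C@H](C)[C@H](OCc1ccc(OC)cc1)C[C@H](O[Si](C)(C)C(C)(C)C)CCCC=O | intermediate
39 | C28–C40 oxirane, mixture of C29 epimers | CCCC[C@H](C)[C@H](OCc1ccc(OC)cc1)C[C@H](O[Si](C)(C)C(C)(C)C)CCCC1CO1 | intermediate
40 | east epoxide, (29S,33R,35R,36S), oxirane C28–C29, C33 TBS ether, C35 PMB ether | CCCC[C@H](C)[C@H](OCc1ccc(OC)cc1)C[C@H](O[Si](C)(C)C(C)(C)C)CCC[C@H]1CO1 | intermediate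
41 | 2-lithio-2-(tert-butyldimethylsilyl)-1,3-dithiane | [Li]C1(SCCCS1)[Si](C)(C)C(C)(C)C | intermediate (not isolated)
42 | C25 lithium alkoxide of the C4–C27 silyl dithiane | CC(C)(C)[Si](C)(C)C1(SCCCS1)C[C@@H](O[Li])CCC[C@H](O[Si](C)(C)C(C)(C)C)CCC[C@H](O[Si](C)(C)C(C)(C)C)CCC[C@H](O[Si](C)(C)C(C)(C)C)CCC[C@@H](O[Si](C)(C)C(C)(C)C)C[C@@H](O[Si](C)(C)C(C)(C)C)CC=C | intermediate (not isolated)
43 | C27-lithiated C4–C27 dithiane with O25 silylated | [Li]C1(SCCCS1)C[C@@H](O[Si](C)(C)C(C)(C)C)CCC[C@H](O[Si](C)(C)C(C)(C)C)CCC[C@H](O[Si](C)(C)C(C)(C)C)CCC[C@H](O[Si](C)(C)C(C)(C)C)CCC[C@@H](O[Si](C)(C)C(C)(C)C)C[C@@H](O[Si](C)(C)C(C)(C)C)CC=C | intermediate (not isolated)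
44 | C4–C40 chain, C27 1,3-dithiane, O25 TBS, C29 OH | CCCC[C@H](C)[C@H](OCc1ccc(OC)cc1)C[C@H](O[Si](C)(C)C(C)(C)C)CCC[C@H](O)CC1(SCCCS1)C[C@@H](O[Si](C)(C)C(C)(C)C)CCC[C@H](O[Si](C)(C)C(C)(C)C)CCC[C@H](O[Si](C)(C)C(C)(C)C)CCC[C@H](O[Si](C)(C)C(C)(C)C)CCC[C@@H](O[Si](C)(C)C(C)(C)C)C[C@@H](O[Si](C)(C)C(C)(C)C)CC=C | intermediate
45 | C27 ketone | CCCC[C@H](C)[C@H](OCc1ccc(OC)cc1)C[C@H](O[Si](C)(C)C(C)(C)C)CCC[C@H](O)CC(=O)C[C@@H](O[Si](C)(C)C(C)(C)C)CCC[C@H](O[Si](C)(C)C(C)(C)C)CCC[C@H](O[Si](C)(C)C(C)(C)C)CCC[C@H](O[Si](C)(C)C(C)(C)C)CCC[C@@H](O[Si](C)(C)C(C)(C)C)C[C@@H](O[Si](C)(C)C(C)(C)C)CC=C | intermediate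
46 | C27,C29 anti-diol | CCCC[C@H](C)[C@H](OCc1ccc(OC)cc1)C[C@H](O[Si](C)(C)C(C)(C)C)CCC[C@H](O)C[C@@H](O)C[C@@H](O[Si](C)(C)C(C)(C)C)CCC[C@H](O[Si](C)(C)C(C)(C)C)CCC[C@H](O[Si](C)(C)C(C)(C)C)CCC[C@H](O[Si](C)(C)C(C)(C)C)CCC[C@@H](O[Si](C)(C)C(C)(C)C)C[C@@H](O[Si](C)(C)C(C)(C)C)CC=C | intermediate
47 | C4–C40 nona-silyl ether, PMBO–C35, alkene C4=C5 | CCCC[C@H](C)[C@H](OCc1ccc(OC)cc1)C[C@H](O[Si](C)(C)C(C)(C)C)CCC[C@H](O[Si](C)(C)C(C)(C)C)C[C@@H](O[Si](C)(C)C(C)(C)C)C[C@@H](O[Si](C)(C)C(C)(C)C)CCC[C@H](O[Si](C)(C)C(C)(C)C)CCC[C@H](O[Si](C)(C)C(C)(C)C)CCC[C@H](O[Si](C)(C)C(C)(C)C)CCC[C@@H](O[Si](C)(C)C(C)(C)C)C[C@@H](O[Si](C)(C)C(C)(C)C)CC=C | intermediate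
48 | methyl but-2-ynoate | CC#CC(=O)OC | starting material
49 | methyl (Z)-3-iodobut-2-enoate | COC(=O)/C=C(/C)I | intermediate
50 | C4 B-alkyl-9-borabicyclo[3.3.1]nonane of 47 | CCCC[C@H](C)[C@H](OCc1ccc(OC)cc1)C[C@H](O[Si](C)(C)C(C)(C)C)CCC[C@H](O[Si](C)(C)C(C)(C)C)C[C@@H](O[Si](C)(C)C(C)(C)C)C[C@@H](O[Si](C)(C)C(C)(C)C)CCC[C@H](O[Si](C)(C)C(C)(C)C)CCC[C@H](O[Si](C)(C)C(C)(C)C)CCC[C@H](O[Si](C)(C)C(C)(C)C)CCC[C@@H](O[Si](C)(C)C(C)(C)C)C[C@@H](O[Si](C)(C)C(C)(C)C)CCCB1C2CCCC1CCC2 | intermediate (not isolated)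
51 | C1–C40 methyl (Z)-enoate, PMBO–C35, nine TBS ethers | CCCC[C@H](C)[C@H](OCc1ccc(OC)cc1)C[C@H](O[Si](C)(C)C(C)(C)C)CCC[C@H](O[Si](C)(C)C(C)(C)C)C[C@@H](O[Si](C)(C)C(C)(C)C)C[C@@H](O[Si](C)(C)C(C)(C)C)CCC[C@H](O[Si](C)(C)C(C)(C)C)CCC[C@H](O[Si](C)(C)C(C)(C)C)CCC[C@H](O[Si](C)(C)C(C)(C)C)CCC[C@@H](O[Si](C)(C)C(C)(C)C)C[C@@H](O[Si](C)(C)C(C)(C)C)CCC/C(C)=C\C(=O)OC | intermediate
52 | C35 alcohol methyl ester | CCCC[C@H](C)[C@H](O)C[C@H](O[Si](C)(C)C(C)(C)C)CCC[C@H](O[Si](C)(C)C(C)(C)C)C[C@@H](O[Si](C)(C)C(C)(C)C)C[C@@H](O[Si](C)(C)C(C)(C)C)CCC[C@H](O[Si](C)(C)C(C)(C)C)CCC[C@H](O[Si](C)(C)C(C)(C)C)CCC[C@H](O[Si](C)(C)C(C)(C)C)CCC[C@@H](O[Si](C)(C)C(C)(C)C)C[C@@H](O[Si](C)(C)C(C)(C)C)CCC/C(C)=C\C(=O)OC | intermediate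
53 | seco acid | CCCC[C@H](C)[C@H](O)C[C@H](O[Si](C)(C)C(C)(C)C)CCC[C@H](O[Si](C)(C)C(C)(C)C)C[C@@H](O[Si](C)(C)C(C)(C)C)C[C@@H](O[Si](C)(C)C(C)(C)C)CCC[C@H](O[Si](C)(C)C(C)(C)C)CCC[C@H](O[Si](C)(C)C(C)(C)C)CCC[C@H](O[Si](C)(C)C(C)(C)C)CCC[C@@H](O[Si](C)(C)C(C)(C)C)C[C@@H](O[Si](C)(C)C(C)(C)C)CCC/C(C)=C\C(=O)O | intermediate
54 | mixed anhydride of 53 with 2-methyl-6-nitrobenzoic acid | CCCC[C@H](C)[C@H](O)C[C@H](O[Si](C)(C)C(C)(C)C)CCC[C@H](O[Si](C)(C)C(C)(C)C)C[C@@H](O[Si](C)(C)C(C)(C)C)C[C@@H](O[Si](C)(C)C(C)(C)C)CCC[C@H](O[Si](C)(C)C(C)(C)C)CCC[C@H](O[Si](C)(C)C(C)(C)C)CCC[C@H](O[Si](C)(C)C(C)(C)C)CCC[C@@H](O[Si](C)(C)C(C)(C)C)C[C@@H](O[Si](C)(C)C(C)(C)C)CCC/C(C)=C\C(=O)OC(=O)c1c(C)cccc1[N+](=O)[O-] | intermediate (not isolated)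
55 | nona-TBS 36-membered macrolactone | CCCC[C@H](C)[C@H]1C[C@H](O[Si](C)(C)C(C)(C)C)CCC[C@H](O[Si](C)(C)C(C)(C)C)C[C@@H](O[Si](C)(C)C(C)(C)C)C[C@@H](O[Si](C)(C)C(C)(C)C)CCC[C@H](O[Si](C)(C)C(C)(C)C)CCC[C@H](O[Si](C)(C)C(C)(C)C)CCC[C@H](O[Si](C)(C)C(C)(C)C)CCC[C@@H](O[Si](C)(C)C(C)(C)C)C[C@@H](O[Si](C)(C)C(C)(C)C)CCC/C(C)=C\C(=O)O1 | intermediate
56 | CNP0126363.4 | CCCC[C@H](C)[C@H]1C[C@H](O)CCC[C@H](O)C[C@@H](O)C[C@@H](O)CCC[C@H](O)CCC[C@H](O)CCC[C@H](O)CCC[C@@H](O)C[C@@H](O)CCC/C(C)=C\C(=O)O1 | target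

**Step count**

Total: 41 steps. Longest linear sequence: 28 steps (steps 2–20, 32–35 and 37–41).

**Steps most likely to fail**

Step 32. The silyl group may migrate before the first alkylation is complete, so that one epoxide is consumed twice, or the second opening may stall because the long lipophilic anion aggregates. The fallback makes the two C–C bonds one at a time by classical dithiane alkylation. It sets out from 25 and 1: 2-lithio-1,3-dithiane 2 (n-BuLi, THF, −20 °C) opens 25 at C26 to give the C25 alcohol, hydroxy dithiane F1. Silylation with TBSOTf and 2,6-lutidine gives the C25 silyl ether F2. t-BuLi in THF/HMPA at −78 °C metalates C27 of F2 to the same anion 43, and alkylation with 40 at C28 returns to the route at 44.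

Step 40. Activation of the conjugated acid may scramble the C2=C3 geometry or shift the double bond out of conjugation through a dienolate or vinylketene, and intermolecular esterification may compete with closure of the large ring. The fallback closes the ring at C3–C4 instead of O35–C1. It sets out from 47: DDQ frees O35 to give the C35 alcohol F3. F3 is esterified with (Z)-3-iodobut-2-enoic acid F4 (from commercial but-2-ynoic acid, NaI, AcOH, 115 °C) using N,N′-diisopropylcarbodiimide and catalytic DMAP at 0 °C, giving the C35 iodoenoate ester F5. Hydroboration of the C4=C5 alkene with 9-BBN gives the alkylborane F6, and an intramolecular B-alkyl Suzuki–Miyaura coupling (Pd(dppf)Cl2, AsPh3, Cs2CO3, DMF/THF/H2O, high dilution) returns to the route at 55.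

Step 19. The unbranched aldehyde may enolise and self-condense under the basic ylide conditions, which would erode material at the end of the longest sequence. The fallback adds C26 as a carbenoid at low temperature. It sets out from 23: chloromethyllithium, generated in the presence of 23 from chloroiodomethane and MeLi·LiBr in THF at −78 °C, adds to the formyl group to give the C25-epimeric chlorohydrin F7. K2CO3 in MeOH closes F7 to the oxirane, returning to the route at 24 before the resolution of step 20.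

**Further compounds**

F1 | step 32 | C4–C27 hydroxy dithiane (C25 OH, C27 dithiane CH) | C1(SCCCS1)C[C@@H](O)CCC[C@H](O[Si](C)(C)C(C)(C)C)CCC[C@H](O[Si](C)(C)C(C)(C)C)CCC[C@H](O[Si](C)(C)C(C)(C)C)CCC[C@@H](O[Si](C)(C)C(C)(C)C)C[C@@H](O[Si](C)(C)C(C)(C)C)CC=C
F2 | step 32 | C4–C27 dithiane with O25 TBS ether | C1(SCCCS1)C[C@@H](O[Si](C)(C)C(C)(C)C)CCC[C@H](O[Si](C)(C)C(C)(C)C)CCC[C@H](O[Si](C)(C)C(C)(C)C)CCC[C@H](O[Si](C)(C)C(C)(C)C)CCC[C@@H](O[Si](C)(C)C(C)(C)C)C[C@@H](O[Si](C)(C)C(C)(C)C)CC=C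
F3 | step 40 | C4–C40 nona-silyl ether with free C35 hydroxyl | CCCC[C@H](C)[C@H](O)C[C@H](O[Si](C)(C)C(C)(C)C)CCC[C@H](O[Si](C)(C)C(C)(C)C)C[C@@H](O[Si](C)(C)C(C)(C)C)C[C@@H](O[Si](C)(C)C(C)(C)C)CCC[C@H](O[Si](C)(C)C(C)(C)C)CCC[C@H](O[Si](C)(C)C(C)(C)C)CCC[C@H](O[Si](C)(C)C(C)(C)C)CCC[C@@H](O[Si](C)(C)C(C)(C)C)C[C@@H](O[Si](C)(C)C(C)(C)C)CC=C
F4 | step 40 | (Z)-3-iodobut-2-enoic acid | C/C(I)=C/C(=O)O
F5 | step 40 | C35 (Z)-3-iodobut-2-enoate ester of F3 | CCCC[C@H](C)[C@H](OC(=O)/C=C(/C)I)C[C@H](O[Si](C)(C)C(C)(C)C)CCC[C@H](O[Si](C)(C)C(C)(C)C)C[C@@H](O[Si](C)(C)C(C)(C)C)C[C@@H](O[Si](C)(C)C(C)(C)C)CCC[C@H](O[Si](C)(C)C(C)(C)C)CCC[C@H](O[Si](C)(C)C(C)(C)C)CCC[C@H](O[Si](C)(C)C(C)(C)C)CCC[C@@H](O[Si](C)(C)C(C)(C)C)C[C@@H](O[Si](C)(C)C(C)(C)C)CC=C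
F6 | step 40 | C4 B-alkyl-9-borabicyclo[3.3.1]nonane of F5 | CCCC[C@H](C)[C@H](OC(=O)/C=C(/C)I)C[C@H](O[Si](C)(C)C(C)(C)C)CCC[C@H](O[Si](C)(C)C(C)(C)C)C[C@@H](O[Si](C)(C)C(C)(C)C)C[C@@H](O[Si](C)(C)C(C)(C)C)CCC[C@H](O[Si](C)(C)C(C)(C)C)CCC[C@H](O[Si](C)(C)C(C)(C)C)CCC[C@H](O[Si](C)(C)C(C)(C)C)CCC[C@@H](O[Si](C)(C)C(C)(C)C)C[C@@H](O[Si](C)(C)C(C)(C)C)CCCB1C2CCCC1CCC2
F7 | step 19 | C4–C26 chlorohydrin (C26 Cl, C25 OH, both C25 epimers) | ClCC(O)CCC[C@H](O[Si](C)(C)C(C)(C)C)CCC[C@H](O[Si](C)(C)C(C)(C)C)CCC[C@H](O[Si](C)(C)C(C)(C)C)CCC[C@@H](O[Si](C)(C)C(C)(C)C)C[C@@H](O[Si](C)(C)C(C)(C)C)CC=C
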